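**Retrosynthetic overview**
1. The target is (2S)-7,4'-dihydroxy-6,8-diprenylflavanone. The last operation is removal of two MOM ethers. Before it, the 2S enantiomer is selected from the racemic bis-MOM flavanone by asymmetric transfer hydrogenation run as a kinetic resolution.
2. Ring C is opened at O1–C2 (retro-oxa-Michael) to give a 2'-hydroxychalcone.
3. Key disconnection: the chalcone C(alpha)=C(beta) bond (future C3–C2). It is made by an intermolecular Claisen–Schmidt aldol condensation of a ring A methyl ketone with a ring B aldehyde.
4. In the ring A ketone, both prenyl groups come from allyl groups by cross-metathesis. The allyl groups come from two rounds of O-allylation and Claisen rearrangement on 2,4-dihydroxyacetophenone.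
5. Ring order: rings A and B are bought as arenes. Ring C is the only ring made, and it is closed after the aldol step.

Assumption: the stereocentre in the SMILES is read as 2S. The sense of the kinetic resolution is taken from the usual TsDPEN model and is confirmed by CD and chiral HPLC on the first run.

**Route**

Step 1
Reactants: 1 2,4-dihydroxyacetophenone
Product: 2 1-[4-(allyloxy)-2-hydroxyphenyl]ethan-1-one
Conditions: allyl bromide (1.1 equiv), K2CO3 (1.2 equiv), acetone, reflux, 8 h
Reagents that add atoms: allyl bromide, C=CCBr
Why: Williamson ether synthesis, in which the 2-OH is hydrogen-bonded to the acetyl C=O and is much less nucleophilic, so one equivalent of allyl bromide alkylates only the 4-OH.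

Step 2
Reactants: 2 1-[4-(allyloxy)-2-hydroxyphenyl]ethan-1-one
Product: 4 1-(3-allyl-2,4-dihydroxyphenyl)ethan-1-one, via ortho-dienone 3 (not isolated)
Conditions: PhNEt2, 205 °C, N2, 5 h
Reagents that add atoms: none
Why: Aromatic Claisen rearrangement ([3,3] shift, then tautomerisation of 3), in which the chelated 2-hydroxy ketone sends the allyl group mainly to C3, and any minor C5 isomer would converge on the same 7 after steps 3 and 4.

Step 3
Reactants: 4 1-(3-allyl-2,4-dihydroxyphenyl)ethan-1-one
Product: 5 1-[3-allyl-4-(allyloxy)-2-hydroxyphenyl]ethan-1-one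
Conditions: allyl bromide (1.2 equiv), K2CO3 (1.5 equiv), acetone, reflux, 12 h
Reagents that add atoms: allyl bromide, C=CCBr
Why: A second Williamson ether synthesis, again selective for the non-chelated 4-OH.

Step 4
Reactants: 5 1-[3-allyl-4-(allyloxy)-2-hydroxyphenyl]ethan-1-one
Product: 7 1-(3,5-diallyl-2,4-dihydroxyphenyl)ethan-1-one, via ortho-dienone 6 (not isolated)
Conditions: PhNEt2, 205 °C, N2, 6 h
Reagents that add atoms: none
Why: Aromatic Claisen rearrangement in which C3 is blocked, so C5 is the only ortho position that can rearomatise after the [3,3] shift and a single product forms.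

Step 5
Reactants: 7 1-(3,5-diallyl-2,4-dihydroxyphenyl)ethan-1-one
Product: 8 1-[3,5-diallyl-2-hydroxy-4-(methoxymethoxy)phenyl]ethan-1-one
Conditions: MOMCl (1.3 equiv), K2CO3 (2.5 equiv), acetone, rt to reflux, 4 h
Reagents that add atoms: chloromethyl methyl ether (MOMCl), COCCl
Why: Phenol O-alkylation (MOM protection), in which the small and very reactive MOMCl reaches the flanked 4-OH while the chelated 2-OH, needed later as the ring C nucleophile, stays free.

Step 6
Reactants: 8 1-[3,5-diallyl-2-hydroxy-4-(methoxymethoxy)phenyl]ethan-1-one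
Product: 9 1-[2-hydroxy-4-(methoxymethoxy)-3,5-bis(3-methylbut-2-en-1-yl)phenyl]ethan-1-one
Conditions: second-generation Grubbs catalyst RuCl2(=CHPh)(PCy3)(H2IMes) (5 mol %), 2-methylbut-2-ene/CH2Cl2 (1:1), 40 °C, sealed tube, 16 h
Reagents that add atoms: 2-methylbut-2-ene, CC=C(C)C
Why: Olefin cross-metathesis, in which a large excess of the trisubstituted alkene converts both terminal allyl groups to prenyl groups, loss of propene drives the reaction, and phenol, ketone and MOM ether are tolerated.

Step 7
Reactants: 10 4-hydroxybenzaldehyde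
Product: 11 4-(methoxymethoxy)benzaldehyde
Conditions: MOMCl (1.2 equiv), K2CO3 (2 equiv), acetone, rt, 4 h
Reagents that add atoms: chloromethyl methyl ether (MOMCl), COCCl
Why: Phenol O-alkylation (MOM protection), which keeps the aldehyde from turning into an unreactive phenoxide in the basic aldol step.

Step 8
Reactants: 9 1-[2-hydroxy-4-(methoxymethoxy)-3,5-bis(3-methylbut-2-en-1-yl)phenyl]ethan-1-one, 11 4-(methoxymethoxy)benzaldehyde
Product: 13 (E)-2'-hydroxy-4,4'-bis(methoxymethoxy)-3',5'-diprenylchalcone, via aldol adduct 12 (not isolated)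
Conditions: KOH (12 equiv), EtOH/H2O (4:1), 0 °C to rt, 36 h; then cold 1 M citric acid to pH 5
Reagents that add atoms: none
Why: Claisen–Schmidt crossed aldol condensation, in which the enolate of methyl ketone 9 adds to the non-enolisable aldehyde 11 to form the future C3–C2 bond, E1cB loss of water from 12 gives the E-chalcone, strong base keeps the chalcone open as its phenoxide, and MOM and prenyl groups are inert to KOH.

Step 9
Reactants: 13 (E)-2'-hydroxy-4,4'-bis(methoxymethoxy)-3',5'-diprenylchalcone
Product: 14 racemic 7,4'-bis(methoxymethoxy)-6,8-diprenylflavanone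
Conditions: NaOAc (10 equiv), EtOH, reflux, 36 h; SiO2, recovered 13 resubmitted
Reagents that add atoms: none
Why: Intramolecular oxa-Michael addition (chalcone–flavanone isomerisation), in which a weak base lets the 2'-OH add to the enone and close ring C, creating C2 as a racemate under equilibrium control.

Step 10
Reactants: 14 racemic 7,4'-bis(methoxymethoxy)-6,8-diprenylflavanone
Product: 15 (2S)-7,4'-bis(methoxymethoxy)-6,8-diprenylflavanone
Conditions: RhCl(Cp*)[(R,R)-TsDPEN] (1 mol %), HCO2H/Et3N (5:2), EtOAc, rt, stopped at 52–55 % conversion (chiral HPLC); SiO2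
Reagents that add atoms: none
Why: Noyori-type asymmetric transfer hydrogenation run as a kinetic resolution, in which the (R,R)-catalyst makes 4R alcohols and is matched only with the 2R ketone (2,4-cis product), so that enantiomer is removed as a polar flavan-4-ol while the 2S ketone stays untouched in high ee, and prenyl alkenes and MOM ethers do not react.

Step 11
Reactants: 15 (2S)-7,4'-bis(methoxymethoxy)-6,8-diprenylflavanone
Product: 16 (2S)-7,4'-dihydroxy-6,8-diprenylflavanone
Conditions: 3 M aq HCl/MeOH (1:4), 45 °C, 2 h; work-up kept at pH 5–6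
Reagents that add atoms: none
Why: Acid-catalysed acetal solvolysis (MOM cleavage), in which C2 is configurationally safe because flavanone racemisation runs through base-induced ring opening, and short exposure to dilute acid leaves the prenyl groups uncyclised.

**Compound list**
1 | 2,4-dihydroxyacetophenone | CC(=O)c1ccc(O)cc1O | starting material
2 | 1-[4-(allyloxy)-2-hydroxyphenyl]ethan-1-one | CC(=O)c1ccc(OCC=C)cc1O | intermediate
3 | 4-acetyl-6-allyl-5-hydroxycyclohexa-2,4-dien-1-one (racemic, not isolated) | CC(=O)C1=C(O)C(CC=C)C(=O)C=C1 | intermediate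
4 | 1-(3-allyl-2,4-dihydroxyphenyl)ethan-1-one | CC(=O)c1ccc(O)c(CC=C)c1O | intermediate
5 | 1-[3-allyl-4-(allyloxy)-2-hydroxyphenyl]ethan-1-one | CC(=O)c1ccc(OCC=C)c(CC=C)c1O | intermediate
6 | 4-acetyl-2,6-diallyl-3-hydroxycyclohexa-2,4-dien-1-one (racemic, not isolated) | CC(=O)C1=CC(CC=C)C(=O)C(CC=C)=C1O | intermediate
7 | 1-(3,5-diallyl-2,4-dihydroxyphenyl)ethan-1-one | CC(=O)c1cc(CC=C)c(O)c(CC=C)c1O | intermediate
8 | 1-[3,5-diallyl-2-hydroxy-4-(methoxymethoxy)phenyl]ethan-1-one | CC(=O)c1cc(CC=C)c(OCOC)c(CC=C)c1O | intermediate
9 | 1-[2-hydroxy-4-(methoxymethoxy)-3,5-bis(3-methylbut-2-en-1-yl)phenyl]ethan-1-one | CC(=O)c1cc(CC=C(C)C)c(OCOC)c(CC=C(C)C)c1O | intermediate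
10 | 4-hydroxybenzaldehyde | O=Cc1ccc(O)cc1 | starting material
11 | 4-(methoxymethoxy)benzaldehyde | COCOc1ccc(C=O)cc1 | intermediate
12 | racemic 3-hydroxy-1-[2-hydroxy-4-(methoxymethoxy)-3,5-diprenylphenyl]-3-[4-(methoxymethoxy)phenyl]propan-1-one (not isolated) | COCOc1ccc(cc1)C(O)CC(=O)c1cc(CC=C(C)C)c(OCOC)c(CC=C(C)C)c1O | intermediate
13 | (E)-2'-hydroxy-4,4'-bis(methoxymethoxy)-3',5'-diprenylchalcone | COCOc1ccc(/C=C/C(=O)c2cc(CC=C(C)C)c(OCOC)c(CC=C(C)C)c2O)cc1 | intermediate
14 | racemic 7,4'-bis(methoxymethoxy)-6,8-diprenylflavanone | CC(C)=CCc1cc2c(c(CC=C(C)C)c1OCOC)OC(c1ccc(OCOC)cc1)CC2=O | intermediate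
15 | (2S)-7,4'-bis(methoxymethoxy)-6,8-diprenylflavanone | CC(C)=CCc1cc2c(c(CC=C(C)C)c1OCOC)O[C@H](c1ccc(OCOC)cc1)CC2=O | intermediate
16 | (2S)-7,4'-dihydroxy-6,8-diprenylflavanone | CC(C)=CCc1cc2c(c(CC=C(C)C)c1O)O[C@H](c1ccc(O)cc1)CC2=O | target

**Step count**
- Total steps: 11.
- Longest linear sequence: 10 (steps 1–6 and 8–11).

**Steps most likely to fail, with fallbacks**

**Step 9** may stall because the oxa-Michael closure is an equilibrium, and the electron-rich ring B makes the enone a poor acceptor. The fallback closes ring C by substitution at C2 instead of by conjugate addition. It sets out from 9, together with 11.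
- The phenoxide-enolate dianion of 9 (LiN(i-Pr)2, 2.2 equiv, THF, −78 °C) is added to 11.
- The mixture is quenched cold with AcOH, so that the aldol adduct 12 is isolated instead of being dehydrated.
- An intramolecular Mitsunobu etherification (PPh3, DIAD, THF, 0 °C) then forms O1–C2 irreversibly and comes back to the route at 14.
- Any 13 formed by elimination is fed into step 9.
- This fallback makes no compound outside the list (F0).

**Step 10** may show a lower selectivity factor than simple flavanones do, because of the two prenyl groups and the flanked 7-OMOM. The fallback replaces catalytic kinetic resolution with physical resolution. It sets out from 14 and comes back at 15.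
- The racemate is separated by preparative chiral-phase SFC or HPLC on an amylose tris(3,5-dimethylphenylcarbamate) phase, which resolves flavanones well.
- The 2S fraction is identified by CD: a positive band near 330 nm and a negative band near 290 nm.
- This fallback makes no compound outside the list (F0).

**Step 11** may cause some chroman formation between the freed 7-OH and a neighbouring prenyl group, or some loss of ee, since enantiopure material is warmed in acid. The fallback moves the acid step to the racemic stage and changes the protecting group. It sets out from 14 and comes back at 16.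
- 14 is deprotected with HCl/MeOH at the racemic stage, where only chemical yield matters, to give racemic 7,4'-dihydroxy-6,8-diprenylflavanone F1.
- Silylation with TBSOTf and 2,6-lutidine (CH2Cl2, −20 °C) gives racemic 7,4'-bis(tert-butyldimethylsilyloxy)-6,8-diprenylflavanone F2.
- The same transfer-hydrogenation kinetic resolution with RhCl(Cp*)[(R,R)-TsDPEN] leaves (2S)-7,4'-bis(tert-butyldimethylsilyloxy)-6,8-diprenylflavanone F3.
- Et3N·3HF in THF at 0 °C to rt is slightly acidic and never forms a free phenoxide. It removes both silyl groups and delivers 16.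

**Further compounds**
F0 | step 9 | none | none
F0 | step 10 | none | none
F1 | step 11 | racemic 7,4'-dihydroxy-6,8-diprenylflavanone | CC(C)=CCc1cc2c(c(CC=C(C)C)c1O)OC(c1ccc(O)cc1)CC2=O
F2 | step 11 | racemic 7,4'-bis(tert-butyldimethylsilyloxy)-6,8-diprenylflavanone | CC(C)=CCc1cc2c(c(CC=C(C)C)c1O[Si](C)(C)C(C)(C)C)OC(c1ccc(O[Si](C)(C)C(C)(C)C)cc1)CC2=O
F3 | step 11 | (2S)-7,4'-bis(tert-butyldimethylsilyloxy)-6,8-diprenylflavanone | CC(C)=CCc1cc2c(c(CC=C(C)C)c1O[Si](C)(C)C(C)(C)C)O[C@H](c1ccc(O[Si](C)(C)C(C)(C)C)cc1)CC2=O
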